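**Strategy.** The dimer is cut at ring C (C1–C2–C3–C11′–C13′–C5; xanthanolide numbering, lower half primed) into two antipodal, all-cis hexahydrobenzofuranones, both from one arene by hydrogenation and lipase resolution. The upper seven-membered ring (C1, C5–C10) is read as a 2-methylcyclohexanone plus one carbon: C5, the ring carbon next to carbinol C1 that carries C13′, is inserted between C1 and C6 by Sc(OTf)3-catalysed homologation of ketone 9 with TMSCHN2. One operation gives the ring and, after Brook shift, the C1=C5 enol silane, through which C5 is joined to the lower formyl lactone; C1 then takes C2 by carbonyl addition.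

Key step: step 6

Remark on the chemistry: in the given structure the lower half (C7′, C8′, C10′) is the mirror image of the upper half (C7, C8, C10), and C13′ sits cis to the C10 methyl on the upper seven-membered ring. Ring C is therefore assembled stepwise from the C1 ketone, where C5 is set by protonation and C1 by carbonyl addition, and not by a cycloaddition on a pre-formed diene.

Step 1
Reactants: 1 2-methyl-1,4-benzoquinone; 2 1-(tert-butyldimethylsilyloxy)-1-methoxyethene
Product: 4 5-hydroxy-6-methyl-1-benzofuran-2(3H)-one, via silylated aryl acetate 3 (not isolated)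
Conditions: ZnCl2 (10 mol %), CH2Cl2, −78 → 0 °C; then HCl (2 M), MeOH, 50 °C
Reagents that add atoms: none
Why: Mukaiyama–Michael addition of the ketene silyl acetal to the quinone at C5 (para to the methyl group, the position the methyl does not deactivate), tautomerisation to the hydroquinone, then acid-induced desilylation and lactonisation onto the neighbouring phenol; no stereocentre.

Step 2
Reactants: 4 5-hydroxy-6-methyl-1-benzofuran-2(3H)-one
Product: 5 racemic all-cis 5-hydroxy-6-methylhexahydro-1-benzofuran-2(3H)-one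
Conditions: H2 (60 bar), 5% Rh/Al2O3, AcOH, 60 °C
Reagents that add atoms: none
Why: Heterogeneous arene hydrogenation delivers all hydrogens from the catalyst face, so lactone ring fusion, methyl and hydroxyl should come out all-cis (racemate).

Step 3
Reactants: 5 racemic all-cis hydroxy lactone
Product: 6 (3aR,5R,6S,7aR)-6-methyl-2-oxooctahydro-1-benzofuran-5-yl acetate; 7 unreacted (3aS,5S,6R,7aS)-5-hydroxy-6-methylhexahydro-1-benzofuran-2(3H)-one
Conditions: Novozym 435 (Candida antarctica lipase B), vinyl acetate, MTBE, 30 °C, stopped at 50% conversion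
Reagents that add atoms: vinyl acetate, CC(=O)OC=C
Why: Lipase kinetic resolution by transesterification; by the Kazlauskas rule the (5R)-alcohol (larger flanking group CHCH3) should be acylated and the (5S)-alcohol left, and both antipodes are used (6 for the upper half, 7 for the lower half).

Step 4
Reactants: 6 (3aR,5R,6S,7aR) acetate
Product: 8 (3aR,5R,6S,7aR)-5-hydroxy-6-methylhexahydro-1-benzofuran-2(3H)-one
Conditions: Novozym 435, phosphate buffer pH 7, acetone, 30 °C
Reagents that add atoms: none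
Why: Enzymatic ester hydrolysis at neutral pH spares the γ-lactone and should upgrade the enantiomeric purity; no stereocentre is touched.

Step 5
Reactants: 8 (3aR,5R,6S,7aR) alcohol
Product: 9 (3aR,6S,7aR)-6-methylhexahydro-1-benzofuran-2,5-dione
Conditions: Dess–Martin periodinane, NaHCO3, CH2Cl2, 0 °C → rt
Reagents that add atoms: none
Why: Buffered Dess–Martin oxidation of the secondary alcohol; the neutral conditions should not epimerise the α-methyl centre (future C10).

Step 6
Reactants: 9 (3aR,6S,7aR)-6-methylhexahydro-1-benzofuran-2,5-dione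
Product: 11 (3aR,7S,8aR)-7-methyl-6-(trimethylsilyloxy)-3,3a,4,7,8,8a-hexahydro-2H-cyclohepta[b]furan-2-one, via alpha-silyl cycloheptanone 10 (not isolated)
Conditions: TMSCHN2 (1.2 equiv), Sc(OTf)3 (10 mol %), CH2Cl2, −78 → 0 °C, then 40 °C
Reagents that add atoms: trimethylsilyldiazomethane, C[Si](C)(C)C=[N+]=[N-]
Why: Sc(OTf)3 activates the ketone (C1), the diazo carbon of TMSCHN2 adds to it, and the less substituted α-carbon (C6, CH2) migrates to the diazo carbon with loss of N2; this is the Lewis-acid-promoted diazoalkane–ketone homologation (Tiffeneau–Demjanov type). No ring is closed: the six-membered ring of 9 is enlarged to the seven-membered ring by 1,2-shift of the C1–C6 bond onto the new carbon C5. The α-silyl ketone 10 should then undergo 1,3-Brook shift under the Lewis acid to the enol silane, which fixes the double bond at C1=C5 and blocks a second insertion. No stereocentre is formed, and C7, C8 and C10 are untouched because the medium is non-basic. The step needs migration of CH2 over CHCH3, which the α-methyl branch and the bulk of the silylated diazo carbon should secure.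

Step 7
Reactants: 7 (3aS,5S,6R,7aS) alcohol
Product: 12 (3aS,6R,7aS)-6-methylhexahydro-1-benzofuran-2,5-dione
Conditions: Dess–Martin periodinane, NaHCO3, CH2Cl2, 0 °C → rt
Reagents that add atoms: none
Why: Same buffered alcohol oxidation as step 5, in the mirror-image series.

Step 8
Reactants: 12 (3aS,6R,7aS)-6-methylhexahydro-1-benzofuran-2,5-dione
Product: 14 (3aS,7R,8aS)-7-methyl-6-(trimethylsilyloxy)-3,3a,4,7,8,8a-hexahydro-2H-cyclohepta[b]furan-2-one, via alpha-silyl cycloheptanone 13 (not isolated)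
Conditions: TMSCHN2 (1.2 equiv), Sc(OTf)3 (10 mol %), CH2Cl2, −78 → 0 °C, then 40 °C
Reagents that add atoms: trimethylsilyldiazomethane, C[Si](C)(C)C=[N+]=[N-]
Why: Same diazoalkane–ketone homologation and Brook shift as step 6, giving the lower seven-membered ring with the C1′=C5′ enol silane; no new stereocentre.

Step 9
Reactants: 14 lower enol silane
Product: 15 (3aS,7R,8aS)-7-methyl-2-oxo-3,3a,4,7,8,8a-hexahydro-2H-cyclohepta[b]furan-6-yl trifluoromethanesulfonate
Conditions: PhNTf2, CsF, DME, rt
Reagents that add atoms: N-phenylbis(trifluoromethanesulfonimide), O=S(=O)(N(c1ccccc1)S(=O)(=O)C(F)(F)F)C(F)(F)F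
Why: Fluoride cleaves the enol silane to the regiodefined caesium enolate, which PhNTf2 triflates on oxygen (enol silane to enol triflate exchange); the C1′=C5′ position is kept and no strong base meets the lactone.

Step 10
Reactants: 15 lower enol triflate lactone
Product: 16 (3aS,7R,8aS)-3-(hydroxymethylidene)-7-methyl-2-oxo-3,3a,4,7,8,8a-hexahydro-2H-cyclohepta[b]furan-6-yl trifluoromethanesulfonate
Conditions: NaH, HCO2Et, THF, 0 °C → rt; HCl (1 M)
Reagents that add atoms: ethyl formate, CCOC=O
Why: Claisen formylation of the lactone enolate gives the stable hydroxymethylene lactone; the new carbon is the future C13′ and C11′ is planar at this stage.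

Step 11
Reactants: 16 hydroxymethylene lactone
Product: 17 (3S,3aS,7R,8aS)-3-formyl-7-methyl-2-oxo-3-[3-(trimethylsilyl)prop-2-yn-1-yl]-3,3a,4,7,8,8a-hexahydro-2H-cyclohepta[b]furan-6-yl trifluoromethanesulfonate
Conditions: K2CO3, BrCH2C≡CSiMe3, acetone, rt
Reagents that add atoms: 3-bromo-1-(trimethylsilyl)prop-1-yne, C[Si](C)(C)C#CCBr
Why: C-alkylation of the soft hydroxymethylene enolate by a propargylic bromide; the electrophile should enter trans to the ring carbon C6′ on C7′ (convex face of the cis-fused bicycle), which sets quaternary C11′ with the formyl group on the concave face.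

Step 12
Reactants: 11 upper enol silane; 17 lower formyl lactone
Product: 19 beta-hydroxy ketone with C5 bonded to C13′(OH), via silylated aldol 18 (not isolated)
Conditions: Sc(OTf)3 (10 mol %), CH2Cl2, −78 → −20 °C; then HCl (1 M), THF
Reagents that add atoms: none
Why: Mukaiyama aldol addition of the regiodefined enol silane to the non-enolisable neopentyl aldehyde forms the C5–C13′ bond without free enolate, so the formyl group is not transferred; the two new stereocentres are erased in steps 13 and 14.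

Step 13
Reactants: 19 beta-hydroxy ketone
Product: 21 2-alkylidene cycloheptanone (C5=C13′), via mesylate 20 (not isolated)
Conditions: MsCl, Et3N, CH2Cl2, −20 °C → rt
Reagents that add atoms: none
Why: Mesylation and E1cB elimination complete the aldol condensation; the mild amine base at low temperature should leave the C10 methyl centre unchanged, and the alkene geometry is of no consequence.

Step 14
Reactants: 21 2-alkylidene cycloheptanone
Product: 22 saturated ketone with C5–H
Conditions: [(Ph3P)CuH]6, H2O (10 equiv), degassed toluene/THF, rt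
Reagents that add atoms: none
Why: Copper hydride conjugate reduction gives the C1=C5 copper enolate regiospecifically, and water should protonate C5 on the face opposite the pseudoaxial C10 methyl (axial protonation), placing the C13′ methylene cis to that methyl; this is also the more stable 2,7-cis arrangement.

Step 15
Reactants: 22 saturated ketone
Product: 23 tertiary vinyl carbinol at C1
Conditions: CH2=CHMgBr, CeCl3, THF, −78 °C; H2O
Reagents that add atoms: vinylmagnesium bromide, C=C[Mg]Br
Why: Organocerium 1,2-addition; the vinyl group (C2) should enter trans to both flanking substituents (C10 methyl and C5 CH2R, equatorial attack), so the C1 hydroxyl is cis to them, and CeCl3 suppresses enolisation and spares the lactones and the triflate.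

Step 16
Reactants: 23 tertiary vinyl carbinol
Product: 24 Mannich base with CH2NMe2 on C11 of the upper lactone
Conditions: LiN(iPr)2 (2.2 equiv), THF, −78 °C; Me2N=CH2 iodide (Eschenmoser's salt), −78 °C → rt
Reagents that add atoms: N,N-dimethylmethyleneiminium iodide, C[N+](C)=C.[I-]
Why: Mannich reaction of the upper lactone enolate, the only C–H acid left beside the alkoxide (C11′ is quaternary); the new centre at C11 is lost in step 20.

Step 17
Reactants: 24 Mannich base
Product: 25 methyl ketone (acetonyl group on C11′)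
Conditions: AuCl(PPh3) (5 mol %), AgOTf (5 mol %), TsOH·H2O (1.2 equiv), MeOH/H2O, 40 °C
Reagents that add atoms: water, O
Why: Gold-catalysed Markovnikov hydration of the alkyne with protodesilylation gives the methyl ketone (C3, C4, C15 of the upper half); the amine is held as its tosylate salt.

Step 18
Reactants: 25 methyl ketone
Product: 28 ring C enone with C1 hydroxyl, via keto aldehyde 26 (not isolated), via ring-closed aldol 27 (not isolated)
Conditions: O3, TsOH·H2O (1.1 equiv), CH2Cl2/MeOH, −78 °C to indicator end point; Me2S; then pyrrolidine, AcOH, CH2Cl2, rt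
Reagents that add atoms: ozone, [O-][O+]=O
Why: Ozonolysis of the monosubstituted vinyl group (the enol triflate alkene is electron-poor and slower, the amine is protonated) gives the α-hydroxy aldehyde, which should close by amine-catalysed 6-(enolexo)-exo-trig aldol condensation through the internal α-carbon C3 of the methyl ketone to the trans-fused ring C enone; no stereocentre is changed.

Step 19
Reactants: 28 ring C enone enol triflate
Product: 29 dienone with masked upper methylene lactone
Conditions: CH2=CHCOCH3 (5 equiv), Pd(OAc)2 (10 mol %), PPh3 (20 mol %), Et3N, DMF, 60 °C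
Reagents that add atoms: methyl vinyl ketone, C=CC(C)=O
Why: Heck reaction of the cycloheptenyl triflate with methyl vinyl ketone gives the (E)-dienone side chain; the upper α-methylene lactone is still masked, so no competing acceptor is present.

Step 20
Reactants: 29 dienone Mannich base
Product: 31 target CNP0168949.2, via methiodide 30 (not isolated)
Conditions: MeI, CH2Cl2/MeOH, rt; then NaHCO3 (aq.), rt
Reagents that add atoms: none
Why: Quaternisation and Hofmann-type E1cB loss of trimethylamine from the β-ammonio lactone unveil the α-methylene lactone under conditions that spare the enone, the dienone and the tertiary alcohol.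

**Compound list**

1 | 2-methyl-1,4-benzoquinone | CC1=CC(=O)C=CC1=O | starting material
2 | 1-(tert-butyldimethylsilyloxy)-1-methoxyethene | C=C(OC)O[Si](C)(C)C(C)(C)C | starting material
3 | methyl 2-[5-(tert-butyldimethylsilyloxy)-2-hydroxy-4-methylphenyl]acetate | COC(=O)Cc1cc(O[Si](C)(C)C(C)(C)C)c(C)cc1O | intermediate
4 | 5-hydroxy-6-methyl-1-benzofuran-2(3H)-one | O=C1Cc2cc(O)c(C)cc2O1 | intermediate
5 | racemic all-cis 5-hydroxy-6-methylhexahydro-1-benzofuran-2(3H)-one (the (3aR,5R,6S,7aR) enantiomer is drawn) | C1C(=O)O[C@@H]2C[C@H](C)[C@H](O)C[C@H]12 | intermediate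
6 | (3aR,5R,6S,7aR)-6-methyl-2-oxooctahydro-1-benzofuran-5-yl acetate | C1C(=O)O[C@@H]2C[C@H](C)[C@H](OC(C)=O)C[C@H]12 | intermediate
7 | (3aS,5S,6R,7aS)-5-hydroxy-6-methylhexahydro-1-benzofuran-2(3H)-one | C1C(=O)O[C@H]2C[C@@H](C)[C@@H](O)C[C@@H]12 | intermediate
8 | (3aR,5R,6S,7aR)-5-hydroxy-6-methylhexahydro-1-benzofuran-2(3H)-one | C1C(=O)O[C@@H]2C[C@H](C)[C@H](O)C[C@H]12 | intermediate
9 | (3aR,6S,7aR)-6-methylhexahydro-1-benzofuran-2,5-dione | C1C(=O)O[C@@H]2C[C@H](C)C(=O)C[C@H]12 | intermediate
10 | (3aS,7S,8aR)-7-methyl-5-(trimethylsilyl)octahydro-2H-cyclohepta[b]furan-2,6-dione (C5 configuration open) | C1C(=O)O[C@@H]2C[C@H](C)C(=O)C([Si](C)(C)C)C[C@H]12 | intermediate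
11 | (3aR,7S,8aR)-7-methyl-6-(trimethylsilyloxy)-3,3a,4,7,8,8a-hexahydro-2H-cyclohepta[b]furan-2-one | C1C(=O)O[C@@H]2C[C@H](C)C(O[Si](C)(C)C)=CC[C@H]12 | intermediate
12 | (3aS,6R,7aS)-6-methylhexahydro-1-benzofuran-2,5-dione | C1C(=O)O[C@H]2C[C@@H](C)C(=O)C[C@@H]12 | intermediate
13 | (3aR,7R,8aS)-7-methyl-5-(trimethylsilyl)octahydro-2H-cyclohepta[b]furan-2,6-dione (C5 configuration open) | C1C(=O)O[C@H]2C[C@@H](C)C(=O)C([Si](C)(C)C)C[C@@H]12 | intermediate
14 | (3aS,7R,8aS)-7-methyl-6-(trimethylsilyloxy)-3,3a,4,7,8,8a-hexahydro-2H-cyclohepta[b]furan-2-one | C1C(=O)O[C@H]2C[C@@H](C)C(O[Si](C)(C)C)=CC[C@@H]12 | intermediate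
15 | (3aS,7R,8aS)-7-methyl-2-oxo-3,3a,4,7,8,8a-hexahydro-2H-cyclohepta[b]furan-6-yl trifluoromethanesulfonate | C1C(=O)O[C@H]2C[C@@H](C)C(OS(=O)(=O)C(F)(F)F)=CC[C@@H]12 | intermediate
16 | (3aS,7R,8aS)-3-(hydroxymethylidene)-7-methyl-2-oxo-3,3a,4,7,8,8a-hexahydro-2H-cyclohepta[b]furan-6-yl trifluoromethanesulfonate | OC=C1C(=O)O[C@H]2C[C@@H](C)C(OS(=O)(=O)C(F)(F)F)=CC[C@@H]12 | intermediate
17 | (3S,3aS,7R,8aS)-3-formyl-7-methyl-2-oxo-3-[3-(trimethylsilyl)prop-2-yn-1-yl]-3,3a,4,7,8,8a-hexahydro-2H-cyclohepta[b]furan-6-yl trifluoromethanesulfonate | C[Si](C)(C)C#CC[C@]1(C=O)C(=O)O[C@H]2C[C@@H](C)C(OS(=O)(=O)C(F)(F)F)=CC[C@H]21 | intermediate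
18 | silylated aldol: upper cycloheptanone C5 bonded to CH(OSiMe3) (C13′) on C11′ of 17 (C5 and C13′ configurations open) | C1C(=O)O[C@@H]2C[C@H](C)C(=O)C(C(O[Si](C)(C)C)[C@@]3(CC#C[Si](C)(C)C)C(=O)O[C@H]4C[C@@H](C)C(OS(=O)(=O)C(F)(F)F)=CC[C@H]43)C[C@H]12 | intermediate
19 | beta-hydroxy ketone: as 18 with free C13′ hydroxyl | C1C(=O)O[C@@H]2C[C@H](C)C(=O)C(C(O)[C@@]3(CC#C[Si](C)(C)C)C(=O)O[C@H]4C[C@@H](C)C(OS(=O)(=O)C(F)(F)F)=CC[C@H]43)C[C@H]12 | intermediate
20 | mesylate of 19 at the C13′ oxygen | C1C(=O)O[C@@H]2C[C@H](C)C(=O)C(C(OS(C)(=O)=O)[C@@]3(CC#C[Si](C)(C)C)C(=O)O[C@H]4C[C@@H](C)C(OS(=O)(=O)C(F)(F)F)=CC[C@H]43)C[C@H]12 | intermediate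
21 | 2-alkylidene cycloheptanone with C5=C13′ double bond (geometry open) | C1C(=O)O[C@@H]2C[C@H](C)C(=O)C(=C[C@@]3(CC#C[Si](C)(C)C)C(=O)O[C@H]4C[C@@H](C)C(OS(=O)(=O)C(F)(F)F)=CC[C@H]43)C[C@H]12 | intermediate
22 | saturated C1 ketone, C5–H with C13′H2 cis to the C10 methyl | C1C(=O)O[C@@H]2C[C@H](C)C(=O)[C@H](C[C@@]3(CC#C[Si](C)(C)C)C(=O)O[C@H]4C[C@@H](C)C(OS(=O)(=O)C(F)(F)F)=CC[C@H]43)C[C@H]12 | intermediate
23 | C1 tertiary vinyl carbinol (hydroxyl cis to C10 methyl and C13′) | C1C(=O)O[C@@H]2C[C@H](C)[C@@](O)(C=C)[C@H](C[C@@]3(CC#C[Si](C)(C)C)C(=O)O[C@H]4C[C@@H](C)C(OS(=O)(=O)C(F)(F)F)=CC[C@H]43)C[C@H]12 | intermediate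
24 | Mannich base: 23 with CH2NMe2 on C11 (C11 configuration open) | CN(C)CC1C(=O)O[C@@H]2C[C@H](C)[C@@](O)(C=C)[C@H](C[C@@]3(CC#C[Si](C)(C)C)C(=O)O[C@H]4C[C@@H](C)C(OS(=O)(=O)C(F)(F)F)=CC[C@H]43)C[C@H]12 | intermediate
25 | methyl ketone: 24 with the silylpropargyl group hydrated to 2-oxopropyl | CN(C)CC1C(=O)O[C@@H]2C[C@H](C)[C@@](O)(C=C)[C@H](C[C@@]3(CC(C)=O)C(=O)O[C@H]4C[C@@H](C)C(OS(=O)(=O)C(F)(F)F)=CC[C@H]43)C[C@H]12 | intermediate
26 | keto aldehyde: 25 with the vinyl group cleaved to formyl (C2) | CN(C)CC1C(=O)O[C@@H]2C[C@H](C)[C@@](O)(C=O)[C@H](C[C@@]3(CC(C)=O)C(=O)O[C@H]4C[C@@H](C)C(OS(=O)(=O)C(F)(F)F)=CC[C@H]43)C[C@H]12 | intermediate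
27 | ring-closed aldol with C2 hydroxyl and C3–H (both configurations open) | CN(C)CC1C(=O)O[C@@H]2C[C@H](C)[C@@]3(O)C(O)C(C(C)=O)[C@]4(C[C@@H]3C[C@H]12)C(=O)O[C@H]1C[C@@H](C)C(OS(=O)(=O)C(F)(F)F)=CC[C@H]14 | intermediate
28 | ring C enone with C1 hydroxyl, lower enol triflate and C11 CH2NMe2 | CN(C)CC1C(=O)O[C@@H]2C[C@H](C)[C@@]3(O)C=C(C(C)=O)[C@]4(C[C@@H]3C[C@H]12)C(=O)O[C@H]1C[C@@H](C)C(OS(=O)(=O)C(F)(F)F)=CC[C@H]14 | intermediate
29 | 28 with the triflate replaced by the (E)-3-oxobut-1-enyl side chain | CN(C)CC1C(=O)O[C@@H]2C[C@H](C)[C@@]3(O)C=C(C(C)=O)[C@]4(C[C@@H]3C[C@H]12)C(=O)O[C@H]1C[C@@H](C)C(/C=C/C(C)=O)=CC[C@H]14 | intermediate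
30 | trimethylammonium iodide of 29 | C[N+](C)(C)CC1C(=O)O[C@@H]2C[C@H](C)[C@@]3(O)C=C(C(C)=O)[C@]4(C[C@@H]3C[C@H]12)C(=O)O[C@H]1C[C@@H](C)C(/C=C/C(C)=O)=CC[C@H]14.[I-] | intermediate
31 | CNP0168949.2 | C=C1C(=O)O[C@@H]2C[C@H](C)[C@@]3(O)C=C(C(C)=O)[C@]4(C[C@@H]3C[C@H]12)C(=O)O[C@H]1C[C@@H](C)C(/C=C/C(C)=O)=CC[C@H]14 | target

**Totals**

Total step count: 20. Longest linear sequence: 17 steps (steps 1–3, 7–11, 12–20).

**Steps most likely to fail**

Step 6 (key step). The methyl-bearing α-carbon may migrate in place of CH2, a second carbon may be inserted, or the silyl shift may stop halfway and give mixtures. The fallback keeps the one-carbon enlargement of the same ring but goes through a siloxycyclopropane, and it sets out from 9. LiN(iPr)2 and Me3SiCl at −78 °C give the kinetic trimethylsilyl enol ether of 9 on the CH2 side F1. Cyclopropanation with Et2Zn and CH2I2 gives the siloxybicyclo[4.1.0]heptane F2. FeCl3 in DMF opens the internal cyclopropane bond to the ring-enlarged 3-chlorocycloheptanone F3, and NaOAc in MeOH eliminates HCl to the cyclohept-2-enone F4. 1,4-Reduction with LiBH(s-Bu)3 at −78 °C and trapping with Me3SiCl should return the route at enol silane 11.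

Step 11. The hydroxymethylene enolate may be alkylated on oxygen in place of carbon, and the carbonate may cleave the formyl group from the quaternary product. The fallback carries the aldehyde as its acetal and sets out from 15. LiN(iPr)2 and Me3SiCl give the ketene silyl acetal F5. HC(OMe)3 with BF3·OEt2 gives the 3-(dimethoxymethyl) lactone F6. A second deprotonation with LiN(iPr)2 and alkylation with BrCH2C≡CSiMe3, again trans to C6′, gives the quaternary acetal F7. Oxalic acid on wet silica should return the route at 17.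

Step 18. Ozone may also attack the enol triflate double bond or the amine side chain, and the free hydroxy aldehyde may rearrange (acyloin shift) before the ring closes. The fallback brings in C2 at the alcohol oxidation level, without ozone, and sets out from 22. (iPrO)Me2SiCH2MgCl with CeCl3 at −78 °C adds with the same facial course as step 15 to give the (silylmethyl) carbinol F8. Tamao oxidation (H2O2, KF, KHCO3) gives the 1,2-diol F9. The Mannich reaction of step 16 (LiN(iPr)2, 3.3 equiv) gives the amino diol F10, and the hydration of step 17 gives the keto diol F11. Parikh–Doering oxidation of the primary alcohol (SO3·pyridine, DMSO, iPr2NEt) should return the route at keto aldehyde 26, which is closed to 28 with pyrrolidine and AcOH as in step 18.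

Further compounds

F1 | step 6 | kinetic trimethylsilyl enol ether of 9 (C1=C6 double bond) | C1C(=O)O[C@@H]2C[C@H](C)C(O[Si](C)(C)C)=C[C@H]12
F2 | step 6 | siloxybicyclo[4.1.0]heptane from F1 (cyclopropane configuration open) | C1C(=O)O[C@@H]2C[C@H](C)C3(O[Si](C)(C)C)CC3[C@H]12
F3 | step 6 | ring-enlarged 3-chlorocycloheptanone (chlorine on C6) | C1C(=O)O[C@@H]2C[C@H](C)C(=O)CC(Cl)[C@H]12
F4 | step 6 | cyclohept-2-enone with C5=C6 double bond | C1C(=O)O[C@@H]2C[C@H](C)C(=O)C=C[C@H]12
F5 | step 11 | trimethylsilyl ketene acetal of lactone 15 | C1=C(O[Si](C)(C)C)O[C@H]2C[C@@H](C)C(OS(=O)(=O)C(F)(F)F)=CC[C@@H]12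
F6 | step 11 | 3-(dimethoxymethyl) lactone from 15 (C3 configuration open) | COC(OC)C1C(=O)O[C@H]2C[C@@H](C)C(OS(=O)(=O)C(F)(F)F)=CC[C@@H]12
F7 | step 11 | dimethyl acetal of 17 | COC(OC)[C@@]1(CC#C[Si](C)(C)C)C(=O)O[C@H]2C[C@@H](C)C(OS(=O)(=O)C(F)(F)F)=CC[C@H]21
F8 | step 18 | C1 carbinol with CH2SiMe2(OiPr) from 22 | C1C(=O)O[C@@H]2C[C@H](C)[C@@](O)(C[Si](C)(C)OC(C)C)[C@H](C[C@@]3(CC#C[Si](C)(C)C)C(=O)O[C@H]4C[C@@H](C)C(OS(=O)(=O)C(F)(F)F)=CC[C@H]43)C[C@H]12
F9 | step 18 | 1,2-diol with C1 hydroxyl and C2 hydroxymethyl | C1C(=O)O[C@@H]2C[C@H](C)[C@@](O)(CO)[C@H](C[C@@]3(CC#C[Si](C)(C)C)C(=O)O[C@H]4C[C@@H](C)C(OS(=O)(=O)C(F)(F)F)=CC[C@H]43)C[C@H]12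
F10 | step 18 | Mannich base of diol F9 | CN(C)CC1C(=O)O[C@@H]2C[C@H](C)[C@@](O)(CO)[C@H](C[C@@]3(CC#C[Si](C)(C)C)C(=O)O[C@H]4C[C@@H](C)C(OS(=O)(=O)C(F)(F)F)=CC[C@H]43)C[C@H]12
F11 | step 18 | keto diol with 2-oxopropyl group on C11′ | CN(C)CC1C(=O)O[C@@H]2C[C@H](C)[C@@](O)(CO)[C@H](C[C@@]3(CC(C)=O)C(=O)O[C@H]4C[C@@H](C)C(OS(=O)(=O)C(F)(F)F)=CC[C@H]43)C[C@H]12
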